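The C1–C6 cyclohexene ring (C1 alkynyl, C2 =CH, C3 OAc, C4 OMe, C5 OH, C6 OH) is opened at the C5–C6 bond between the two free carbinol carbons. These hydroxyls form a cis pair lying trans to the C4 methoxy group, the pattern expected from a samarium-bridged pinacol coupling next to an α-alkoxy centre. One SmI2 operation on an open-chain dialdehyde, a (Z)-2-alkynyl enal (C6) tethered to an α-methoxy aldehyde (C5), therefore closes the six-membered ring and sets C5 and C6 together. The dialdehyde carries C3 as a TBS ether and a TIPS-capped alkyne; C3/C4 derive from D-erythronolactone. C3 acetylation and a final Sonogashira coupling finish the target.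

Key step: step 9

Locants: ring carbons are C1 (sp2, alkyne-bearing), C2 (=CH), C3 (OAc), C4 (OMe), C5 (OH), C6 (OH). Open-chain intermediates use the same labels for the carbons that become these atoms, and CIP descriptors of ring compounds refer to these locants. TBS = tert-butyldimethylsilyl, TES = triethylsilyl, TIPS = triisopropylsilyl.

Assumption: dialdehyde 17 (epimerisable C4, Z-enal) is not purified and is carried crude into step 9.

Step 1
Reactants: 1 D-erythronolactone
Product: 2 2-O-TBS-D-erythronolactone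
Conditions: TBSCl (1.05 equiv), imidazole, DMF, −20 → 0 °C
Reagents that add atoms: tert-butyldimethylsilyl chloride, CC(C)(C)[Si](C)(C)Cl
Why: Imidazole-promoted silyl ether formation, in which the C2 hydroxyl α to the lactone carbonyl is the more acidic of the cis pair and should react first at low temperature (any 3-O-silyl or bis-silyl material would be removed by chromatography), with no stereocentre touched.

Step 2
Reactants: 2 2-O-TBS-D-erythronolactone
Product: 3 2-O-TBS-3-O-methyl-D-erythronolactone
Conditions: Me3OBF4, 1,8-bis(dimethylamino)naphthalene, 4 Å MS, CH2Cl2, 0 °C → rt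
Reagents that add atoms: trimethyloxonium tetrafluoroborate, C[O+](C)C.F[B-](F)(F)F
Why: O-Methylation by an oxonium salt with a non-nucleophilic amine base forms no alkoxide, so silyl migration from O2 and β-elimination of the lactone should not intervene and the configuration is retained.

Step 3
Reactants: 3 2-O-TBS-3-O-methyl-D-erythronolactone
Product: 5 2-O-TBS-3-O-methyl-D-erythrofuranose (lactol; anomer mixture), via aluminium lactolate 4 (not isolated)
Conditions: i-Bu2AlH (1.1 equiv), CH2Cl2, −78 °C; aq. sodium potassium tartrate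
Reagents that add atoms: none
Why: Partial hydride reduction of a γ-lactone, in which the tetrahedral aluminium lactolate is stable at −78 °C and releases the lactol only on work-up, the anomeric mixture being of no consequence.

Step 4
Reactants: 5 2-O-TBS-3-O-methyl-D-erythrofuranose; 6 tetrabromomethane
Product: 8 (2R,3S)-5,5-dibromo-3-(TBS-oxy)-2-methoxypent-4-en-1-ol, via open-chain hydroxy aldehyde 7 (not isolated)
Conditions: PPh3, CBr4, Zn dust (2 equiv each), CH2Cl2, rt, 24 h (ylide pre-formed); then 5, rt → 40 °C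
Reagents that add atoms: tetrabromomethane (6), BrC(Br)(Br)Br
Why: Ramirez/Corey–Fuchs dibromo-olefination (Wittig reaction of Ph3P=CBr2) of the ring-opened aldehyde tautomer, where pre-forming the ylide with zinc leaves no bromophosphonium species to brominate the liberated primary alcohol and the base-free medium leaves the α-silyloxy stereocentre and the silyl ether in place.

Step 5
Reactants: 8 (2R,3S)-5,5-dibromo-3-(TBS-oxy)-2-methoxypent-4-en-1-ol
Product: 9 (3S,4R)-1,1-dibromo-3-(TBS-oxy)-4-methoxy-5-(TES-oxy)pent-1-ene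
Conditions: Et3SiCl, imidazole, CH2Cl2, 0 °C
Reagents that add atoms: chlorotriethylsilane, CC[Si](Cl)(CC)CC
Why: Standard silylation of a primary alcohol, placed here so that no hydroxyl faces the organolithium of step 7 or can add in conjugate fashion to the enal made there.

Step 6
Reactants: 9 (3S,4R)-1,1-dibromo-3-(TBS-oxy)-4-methoxy-5-(TES-oxy)pent-1-ene; 10 (triisopropylsilyl)acetylene
Product: 11 (3Z,5S,6R)-3-bromo-5-(TBS-oxy)-6-methoxy-7-(TES-oxy)-1-(TIPS)hept-3-en-1-yne
Conditions: PdCl2(dppf) (5 mol%), CuI (10 mol%), i-Pr2NH, toluene, rt; 10 (1.1 equiv)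
Reagents that add atoms: (triisopropylsilyl)acetylene (10), C#C[Si](C(C)C)(C(C)C)C(C)C
Why: Sonogashira coupling of a 1,1-dibromoalkene, in which zerovalent palladium inserts selectively into the less hindered C–Br bond trans to the C3 substituent, so the alkyne enters trans to C3 and the remaining bromide, cis to C3, defines the (Z)-bromoenyne.

Step 7
Reactants: 11 (3Z,5S,6R)-3-bromo-5-(TBS-oxy)-6-methoxy-7-(TES-oxy)-1-(TIPS)hept-3-en-1-yne; 12 N,N-dimethylformamide
Product: 15 (2Z,4S,5R)-4-(TBS-oxy)-5-methoxy-6-(TES-oxy)-2-[(TIPS)ethynyl]hex-2-enal, via vinyllithium 13 (not isolated), via lithium hemiaminal alkoxide 14 (not isolated)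
Conditions: t-BuLi (2.1 equiv), Et2O, −78 °C, 15 min; DMF (3 equiv), −78 → −40 °C; pH 7 phosphate buffer, −78 → 0 °C
Reagents that add atoms: N,N-dimethylformamide (12), CN(C)C=O
Why: Bromine–lithium exchange followed by formylation with DMF (Bouveault-type aldehyde synthesis), where exchange at −78 °C should retain the alkene geometry so that the formyl group ends up cis to C3 as ring closure requires, the silyl ethers and the silylalkyne being inert to t-BuLi at this temperature.

Step 8
Reactants: 15 (2Z,4S,5R)-4-(TBS-oxy)-5-methoxy-6-(TES-oxy)-2-[(TIPS)ethynyl]hex-2-enal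
Product: 17 (2Z,4S,5S)-4-(TBS-oxy)-5-methoxy-2-[(TIPS)ethynyl]hex-2-enedial (the dialdehyde), via alkoxysulfonium chloride 16 (not isolated)
Conditions: (COCl)2 (4 equiv), DMSO (8 equiv), CH2Cl2, −78 → −30 °C; Et3N, −78 → −20 °C; used crude
Reagents that add atoms: none
Why: Swern oxidation applied directly to a primary triethylsilyl ether, in which the chlorosulfonium reagent attacks the unhindered silyl ether oxygen, Et3SiCl leaves and the alkoxysulfonium salt collapses to the aldehyde on adding Et3N, while the hindered secondary TBS ether is untouched, a hydroxy enal is never set free and the low temperature protects C4 next to the new aldehyde.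

Step 9
Reactants: 17 (2Z,4S,5S)-4-(TBS-oxy)-5-methoxy-2-[(TIPS)ethynyl]hex-2-enedial
Product: 19 (3S,4R,5S,6S)-3-(TBS-oxy)-4-methoxy-1-[(TIPS)ethynyl]cyclohex-1-ene-5,6-diol, via samarium diolate 18 (not isolated)
Conditions: SmI2 (3 equiv, 0.1 M in THF, no HMPA), t-BuOH (3 equiv), −78 °C, slow addition of 17, then −78 → −30 °C; aq. NaHCO3
Reagents that add atoms: none
Why: SmI2 transfers one electron to the conjugated C6 aldehyde, the more easily reduced carbonyl, and the samarium-bound ketyl attacks the carbonyl carbon of the samarium-coordinated C5 aldehyde, after which a second electron gives the cyclic trivalent-samarium diolate 18 that t-BuOH protonates to 19. The closest known reaction type is the SmI2 pinacol cyclisation of sugar-derived 1,6-dialdehydes to cis-cyclohexane-1,2-diols, here with an enal as one partner. The six-membered ring closes in a 6-exo-trig sense (C6 onto the C5 carbonyl carbon, oxygen outside the ring), the only strain-free option because reaction through the other terminus of the delocalised ketyl, C2, would require a four-membered ring. C6 is set cis to C5 because both oxygens stay bound to samarium while the C–C bond forms, and C5 is set with its oxygen anti to the neighbouring C4 methoxy group to minimise dipole and steric repulsion, which puts both new hydroxyls on the face opposite C4-OMe and C3-OTBS. The step needs carbonyl–carbonyl coupling to outrun over-reduction of the enal and expulsion of the C3 oxygen, and this is secured by the (Z)-geometry fixed in steps 6 and 7 (C6 held next to C5), by the C3 silyl ether being a poor leaving group, by the TIPS shield on the alkyne and by mild, HMPA-free SmI2 at −78 °C under slow addition.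

Step 10
Reactants: 19 (3S,4R,5S,6S)-3-(TBS-oxy)-4-methoxy-1-[(TIPS)ethynyl]cyclohex-1-ene-5,6-diol
Product: 20 5,6-O-isopropylidene derivative of 19 (3S,4R,5S,6S; cis-fused dioxolane)
Conditions: 2,2-dimethoxypropane, PPTS (cat.), CH2Cl2, rt
Reagents that add atoms: 2,2-dimethoxypropane, COC(C)(C)OC
Why: Acetal exchange (acetonide formation), for which only the cis-5,6-diol can form a five-membered dioxolane and PPTS is too weak an acid to cleave the TBS ether.

Step 11
Reactants: 20 5,6-O-isopropylidene derivative of 19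
Product: 21 (3S,4S,5S,6S)-1-ethynyl-5,6-(isopropylidenedioxy)-4-methoxycyclohex-1-en-3-ol
Conditions: Bu4NF (2.5 equiv), THF, 0 °C → rt
Reagents that add atoms: none
Why: Fluoride-induced desilylation, in which Bu4NF cleaves the Si–O bond of the secondary TBS ether and the Si–C(sp) bond of the silylalkyne in one operation while the acetonide is stable to fluoride.

Step 12
Reactants: 21 (3S,4S,5S,6S)-1-ethynyl-5,6-(isopropylidenedioxy)-4-methoxycyclohex-1-en-3-ol
Product: 22 (3S,4S,5S,6S)-3-acetoxy-1-ethynyl-5,6-(isopropylidenedioxy)-4-methoxycyclohex-1-ene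
Conditions: Ac2O, pyridine, DMAP (cat.), CH2Cl2, 0 °C → rt
Reagents that add atoms: acetic anhydride, CC(=O)OC(C)=O
Why: DMAP-catalysed acyl transfer to the only free hydroxyl, with the terminal alkyne and the acetonide inert and the configuration at C3 retained.

Step 13
Reactants: 22 (3S,4S,5S,6S)-3-acetoxy-1-ethynyl-5,6-(isopropylidenedioxy)-4-methoxycyclohex-1-ene
Product: 23 (3S,4R,5S,6S)-3-acetoxy-1-ethynyl-4-methoxycyclohex-1-ene-5,6-diol
Conditions: AcOH–H2O (4:1), 45 °C
Reagents that add atoms: none
Why: Acid-catalysed acetal hydrolysis, in which aqueous acetic acid removes the acetonide while the acetate survives, acetyl migration being blocked because O4 is methylated and the C5 hydroxyl lies on the ring face opposite the C3 acetate.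

Step 14
Reactants: 24 2-methylbut-3-yn-2-ol
Product: 25 (E)-2-methyl-4-(tributylstannyl)but-3-en-2-ol
Conditions: Bu3SnH (1.1 equiv), PdCl2(PPh3)2 (2 mol%), THF, 0 °C → rt
Reagents that add atoms: tributyltin hydride, CCCC[SnH](CCCC)CCCC
Why: Palladium-catalysed hydrostannation, a syn addition of Sn–H across the terminal alkyne with tin directed to the unhindered terminus by the bulky tertiary carbinol, which should give the (E)-vinylstannane, separable from any internal isomer.

Step 15
Reactants: 25 (E)-2-methyl-4-(tributylstannyl)but-3-en-2-ol; 26 2,3-dibromopropene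
Product: 27 (E)-6-bromo-2-methylhepta-3,6-dien-2-ol
Conditions: PdCl2(MeCN)2 (5 mol%), 26 (2 equiv), DMF, rt
Reagents that add atoms: 2,3-dibromopropene (26), C=C(Br)CBr
Why: Stille coupling, in which the allylic C–Br bond of 2,3-dibromopropene adds to zerovalent palladium far faster than the vinylic one and the alkenyl group is transferred from tin with retention, giving the skipped diene with the (E)-alkene and the vinyl bromide intact.

Step 16
Reactants: 23 (3S,4R,5S,6S)-3-acetoxy-1-ethynyl-4-methoxycyclohex-1-ene-5,6-diol; 27 (E)-6-bromo-2-methylhepta-3,6-dien-2-ol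
Product: 28 target CNP0546270.2
Conditions: Pd(PPh3)4 (5 mol%), CuI (10 mol%), Et3N, THF (degassed), rt; 27 (1.3 equiv)
Reagents that add atoms: (E)-6-bromo-2-methylhepta-3,6-dien-2-ol (27), C=C(Br)C/C=C/C(C)(C)O
Why: Sonogashira coupling of the terminal alkyne with the 2-bromoalkene forms the C(sp)–C(sp2) bond, free hydroxyls being tolerated and a tertiary amine base at room temperature giving the allylic acetate no amine nucleophile and little opportunity to ionise on palladium.

Compound list

1 | D-erythronolactone | O=C1[C@H](O)[C@H](O)CO1 | starting material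
2 | 2-O-TBS-D-erythronolactone, (3R,4R)-3-(tert-butyldimethylsilyloxy)-4-hydroxyoxolan-2-one | O=C1[C@H](O[Si](C)(C)C(C)(C)C)[C@H](O)CO1 | intermediate
3 | 2-O-TBS-3-O-methyl-D-erythronolactone, (3R,4R)-3-(tert-butyldimethylsilyloxy)-4-methoxyoxolan-2-one | O=C1[C@H](O[Si](C)(C)C(C)(C)C)[C@H](OC)CO1 | intermediate
4 | diisobutylaluminium lactolate of 5 (not isolated) | CC(C)C[Al](CC(C)C)OC1[C@H](O[Si](C)(C)C(C)(C)C)[C@H](OC)CO1 | intermediate
5 | 2-O-TBS-3-O-methyl-D-erythrofuranose, (3R,4R)-3-(tert-butyldimethylsilyloxy)-4-methoxyoxolan-2-ol, anomer mixture | OC1[C@H](O[Si](C)(C)C(C)(C)C)[C@H](OC)CO1 | intermediate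
6 | tetrabromomethane | BrC(Br)(Br)Br | starting material
7 | (2R,3R)-2-(tert-butyldimethylsilyloxy)-4-hydroxy-3-methoxybutanal, open-chain tautomer of 5 (not isolated) | O=C[C@H](O[Si](C)(C)C(C)(C)C)[C@H](OC)CO | intermediate
8 | (2R,3S)-5,5-dibromo-3-(tert-butyldimethylsilyloxy)-2-methoxypent-4-en-1-ol | BrC(Br)=C[C@H](O[Si](C)(C)C(C)(C)C)[C@H](OC)CO | intermediate
9 | (3S,4R)-1,1-dibromo-3-(tert-butyldimethylsilyloxy)-4-methoxy-5-(triethylsilyloxy)pent-1-ene | BrC(Br)=C[C@H](O[Si](C)(C)C(C)(C)C)[C@H](OC)CO[Si](CC)(CC)CC | intermediate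
10 | (triisopropylsilyl)acetylene | C#C[Si](C(C)C)(C(C)C)C(C)C | starting material
11 | (3Z,5S,6R)-3-bromo-5-(tert-butyldimethylsilyloxy)-6-methoxy-7-(triethylsilyloxy)-1-(triisopropylsilyl)hept-3-en-1-yne | CC(C)[Si](C#C/C(Br)=C/[C@H](O[Si](C)(C)C(C)(C)C)[C@H](OC)CO[Si](CC)(CC)CC)(C(C)C)C(C)C | intermediate
12 | N,N-dimethylformamide | CN(C)C=O | starting material
13 | vinyllithium from 11, lithium in place of bromine with geometry retained (not isolated) | CC(C)[Si](C#C/C([Li])=C/[C@H](O[Si](C)(C)C(C)(C)C)[C@H](OC)CO[Si](CC)(CC)CC)(C(C)C)C(C)C | intermediate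
14 | lithium hemiaminal alkoxide, DMF adduct of 13 (not isolated) | CC(C)[Si](C#C/C(C(O[Li])N(C)C)=C/[C@H](O[Si](C)(C)C(C)(C)C)[C@H](OC)CO[Si](CC)(CC)CC)(C(C)C)C(C)C | intermediate
15 | (2Z,4S,5R)-4-(tert-butyldimethylsilyloxy)-5-methoxy-6-(triethylsilyloxy)-2-[(triisopropylsilyl)ethynyl]hex-2-enal | CC(C)[Si](C#C/C(C=O)=C/[C@H](O[Si](C)(C)C(C)(C)C)[C@H](OC)CO[Si](CC)(CC)CC)(C(C)C)C(C)C | intermediate
16 | alkoxydimethylsulfonium chloride at the C5 oxygen of 15 (not isolated) | CC(C)[Si](C#C/C(C=O)=C/[C@H](O[Si](C)(C)C(C)(C)C)[C@H](OC)CO[S+](C)C)(C(C)C)C(C)C.[Cl-] | intermediate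
17 | (2Z,4S,5S)-4-(tert-butyldimethylsilyloxy)-5-methoxy-2-[(triisopropylsilyl)ethynyl]hex-2-enedial | O=C[C@@H](OC)[C@@H](O[Si](C)(C)C(C)(C)C)/C=C(\C=O)C#C[Si](C(C)C)(C(C)C)C(C)C | intermediate
18 | O5,O6-bis(diiodosamarium) diolate of 19 (not isolated) | CC(C)[Si](C#CC1=C[C@H](O[Si](C)(C)C(C)(C)C)[C@H](OC)[C@@H](O[Sm](I)I)[C@H]1O[Sm](I)I)(C(C)C)C(C)C | intermediate
19 | (3S,4R,5S,6S)-3-(tert-butyldimethylsilyloxy)-4-methoxy-1-[(triisopropylsilyl)ethynyl]cyclohex-1-ene-5,6-diol; 3-O and 4-OMe on one face, 5-OH and 6-OH on the other | CC(C)[Si](C#CC1=C[C@H](O[Si](C)(C)C(C)(C)C)[C@H](OC)[C@@H](O)[C@H]1O)(C(C)C)C(C)C | intermediate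
20 | 5,6-O-isopropylidene derivative of 19 (3S,4R,5S,6S) | CC(C)[Si](C#CC1=C[C@H](O[Si](C)(C)C(C)(C)C)[C@H](OC)[C@H]2OC(C)(C)O[C@@H]12)(C(C)C)C(C)C | intermediate
21 | (3S,4S,5S,6S)-1-ethynyl-5,6-(isopropylidenedioxy)-4-methoxycyclohex-1-en-3-ol | C#CC1=C[C@H](O)[C@H](OC)[C@H]2OC(C)(C)O[C@@H]12 | intermediate
22 | (3S,4S,5S,6S)-3-acetoxy-1-ethynyl-5,6-(isopropylidenedioxy)-4-methoxycyclohex-1-ene | C#CC1=C[C@H](OC(C)=O)[C@H](OC)[C@H]2OC(C)(C)O[C@@H]12 | intermediate
23 | (3S,4R,5S,6S)-3-acetoxy-1-ethynyl-4-methoxycyclohex-1-ene-5,6-diol | C#CC1=C[C@H](OC(C)=O)[C@H](OC)[C@@H](O)[C@H]1O | intermediate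
24 | 2-methylbut-3-yn-2-ol | C#CC(C)(C)O | starting material
25 | (E)-2-methyl-4-(tributylstannyl)but-3-en-2-ol | CCCC[Sn](CCCC)(CCCC)/C=C/C(C)(C)O | intermediate
26 | 2,3-dibromopropene | C=C(Br)CBr | starting material
27 | (E)-6-bromo-2-methylhepta-3,6-dien-2-ol | C=C(Br)C/C=C/C(C)(C)O | intermediate
28 | CNP0546270.2, (3S,4R,5S,6S)-3-acetoxy-1-[(5E)-7-hydroxy-7-methyl-3-methylideneoct-5-en-1-yn-1-yl]-4-methoxycyclohex-1-ene-5,6-diol | C=C(C#CC1=C[C@H](OC(C)=O)[C@H](OC)[C@@H](O)[C@H]1O)C/C=C/C(C)(C)O | target

Total step count: 16. Longest linear sequence: 14 steps (steps 1–13 and 16, from D-erythronolactone 1); the side-chain bromide 27 takes 2 steps (14 and 15).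

Steps most likely to fail

Step 9. The delocalised enal ketyl may be reduced further, may couple between molecules through C2, or may expel the C3 silyloxy group after a second electron transfer before the ring closes; facial control by the C4 methoxy group may also be incomplete. Fallback by ring-closing metathesis and dihydroxylation, setting out from dialdehyde 17: both aldehydes are methylenated by a Wittig reaction (Ph3PCH3Br, KHMDS, THF, −78 °C) to the triene (3E,5S,6R)-5-(tert-butyldimethylsilyloxy)-6-methoxy-3-[(triisopropylsilyl)ethynyl]octa-1,3,7-triene F1. Ring-closing metathesis with the second-generation Grubbs catalyst RuCl2(=CHPh)(PCy3)(H2IMes) in CH2Cl2 joins the two vinyl groups as the C5=C6 bond of (3S,4R)-3-(tert-butyldimethylsilyloxy)-4-methoxy-1-[(triisopropylsilyl)ethynyl]cyclohexa-1,5-diene F2. OsO4 (cat.) with N-methylmorpholine N-oxide in acetone–water should then dihydroxylate the less substituted, more electron-rich C5=C6 bond in syn fashion from the face opposite the C4 methoxy and C3 silyloxy groups, which comes back to the route at diol 19.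

Step 7. The alkynyl-substituted vinyllithium may lose its geometry (equilibration through a cumulenic form) or decompose, and the Z-enal may isomerise under the amine released at work-up. Fallback by carbonylation, setting out from bromoenyne 11: palladium-catalysed methoxycarbonylation (Pd(OAc)2, dppf, CO 1 atm, MeOH, Et3N, DMF, 60 °C) passes through a vinylpalladium species with retention and should give methyl (2Z,4S,5R)-4-(tert-butyldimethylsilyloxy)-5-methoxy-6-(triethylsilyloxy)-2-[(triisopropylsilyl)ethynyl]hex-2-enoate F3. Reduction with i-Bu2AlH (CH2Cl2, −78 °C) gives the allylic alcohol (2Z,4S,5R)-4-(tert-butyldimethylsilyloxy)-5-methoxy-6-(triethylsilyloxy)-2-[(triisopropylsilyl)ethynyl]hex-2-en-1-ol F4. Swern oxidation with excess reagent oxidises the allylic alcohol and, as in step 8, the primary triethylsilyl ether, coming back to the route at dialdehyde 17.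

Step 4. Ring opening of the lactol may be sluggish, the liberated primary hydroxyl may be brominated by residual bromophosphonium species (Appel pathway), or the silyl group may migrate from O3 to the new primary hydroxyl. Fallback through an open-chain amide with the alcohol capped before olefination, setting out from lactone 3: ring opening with Me(MeO)NH·HCl and i-PrMgCl (THF, −20 °C) gives the Weinreb amide (2R,3R)-2-(tert-butyldimethylsilyloxy)-4-hydroxy-N,3-dimethoxy-N-methylbutanamide F5. Immediate silylation (Et3SiCl, imidazole) gives (2R,3R)-2-(tert-butyldimethylsilyloxy)-N,3-dimethoxy-N-methyl-4-(triethylsilyloxy)butanamide F6. Reduction with i-Bu2AlH (THF, −78 °C) gives the aldehyde (2R,3R)-2-(tert-butyldimethylsilyloxy)-3-methoxy-4-(triethylsilyloxy)butanal F7. Corey–Fuchs dibromo-olefination (CBr4, PPh3, Zn, CH2Cl2) of this protected aldehyde comes back to the route at dibromo-olefin 9.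

Further compounds

F1 | step 9 | (3E,5S,6R)-5-(tert-butyldimethylsilyloxy)-6-methoxy-3-[(triisopropylsilyl)ethynyl]octa-1,3,7-triene | C=C[C@@H](OC)[C@@H](O[Si](C)(C)C(C)(C)C)/C=C(\C=C)C#C[Si](C(C)C)(C(C)C)C(C)C
F2 | step 9 | (3S,4R)-3-(tert-butyldimethylsilyloxy)-4-methoxy-1-[(triisopropylsilyl)ethynyl]cyclohexa-1,5-diene | CC(C)[Si](C#CC1=C[C@H](O[Si](C)(C)C(C)(C)C)[C@H](OC)C=C1)(C(C)C)C(C)C
F3 | step 7 | methyl (2Z,4S,5R)-4-(tert-butyldimethylsilyloxy)-5-methoxy-6-(triethylsilyloxy)-2-[(triisopropylsilyl)ethynyl]hex-2-enoate | CC(C)[Si](C#C/C(C(=O)OC)=C/[C@H](O[Si](C)(C)C(C)(C)C)[C@H](OC)CO[Si](CC)(CC)CC)(C(C)C)C(C)C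
F4 | step 7 | (2Z,4S,5R)-4-(tert-butyldimethylsilyloxy)-5-methoxy-6-(triethylsilyloxy)-2-[(triisopropylsilyl)ethynyl]hex-2-en-1-ol | CC(C)[Si](C#C/C(CO)=C/[C@H](O[Si](C)(C)C(C)(C)C)[C@H](OC)CO[Si](CC)(CC)CC)(C(C)C)C(C)C
F5 | step 4 | (2R,3R)-2-(tert-butyldimethylsilyloxy)-4-hydroxy-N,3-dimethoxy-N-methylbutanamide | CON(C)C(=O)[C@H](O[Si](C)(C)C(C)(C)C)[C@H](OC)CO
F6 | step 4 | (2R,3R)-2-(tert-butyldimethylsilyloxy)-N,3-dimethoxy-N-methyl-4-(triethylsilyloxy)butanamide | CON(C)C(=O)[C@H](O[Si](C)(C)C(C)(C)C)[C@H](OC)CO[Si](CC)(CC)CC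
F7 | step 4 | (2R,3R)-2-(tert-butyldimethylsilyloxy)-3-methoxy-4-(triethylsilyloxy)butanal | O=C[C@H](O[Si](C)(C)C(C)(C)C)[C@H](OC)CO[Si](CC)(CC)CC
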